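Its constants are invented; the run is a simulation.

No substrate can reach the side product without first being activated, so the first thing to find in these flasks was how much of the charge the activation gets through in the time.

in all of them: substrate 0.36 M; activator 1.30 equiv; time 80 min
- grey: temperature 25 °C
- blue: temperature 33 °C
- green: temperature 41 °C

* which of these there is most of at the end, counted by the substrate in it, grey (side product / ring / substrate / open dimer / over-reaction product)
* which of these there is most of at the end, counted by the substrate in it, blue (side product / ring / substrate / open dimer / over-reaction product)
* which of these there is most of at the end, counted by the substrate in it, green (side product / ring / substrate / open dimer / over-reaction product)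
* final amount of the leader among these, as a percentage of the substrate charged, in grey
* final amount of the leader among these, as a percentage of the substrate charged, in blue
* final amount of the leader among these, as a percentage of the substrate charged, in green

- percentages count the substrate that a species holds: one open dimer counts as two
- ring is meant together with its crystals
- solid, in amounts per volume of the solution: crystals
- at 25 °C the constants are as listed, elsewhere as the activation energies make them

    substrate + activated form → open dimer (k1 = 0.0014 L mol⁻¹ s⁻¹, Ea1 = 56.0 kJ mol⁻¹)
    activated form → side product (k2 = 7.0 × 10⁻⁴ s⁻¹, Ea2 = 84.0 kJ mol⁻¹)
    activated form → ring (k3 = 3.5 × 10⁻⁴ s⁻¹, Ea3 = 93.0 kJ mol⁻¹)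
    crystals ⇌ ring, rate k4*(cs4 - [ring]) while solid is left; crystals form when [ring] > cs4 (cs4 = 0.30 M, k4 = 0.0058 s⁻¹)
    activator + ring → over-reaction product (k5 = 2.7 × 10⁻⁴ L mol⁻¹ s⁻¹, Ea5 = 62.0 kJ mol⁻¹)
    substrate + activator → activated form (k6 = 5.4 × 10⁻⁴ L mol⁻¹ s⁻¹, Ea6 = 80.0 kJ mol⁻¹)
    (constants at 25 °C)

How much substrate stayed unactivated? In the activation step activator and substrate fall one for one, so that step's second-order rate, taken by itself, integrates in closed form. Let e be the equivalents of activator, and let τ be the activation constant times the substrate charge times (e less one) times the time. In grey τ came to 0.280, and I reckoned 41.7% of the charge unactivated. I called this fraction, (e less one) over (e times exp τ, less one), the survival. It counts activation and nothing else. Raising the constant by its activation energy, I got a survival of 20.1% in blue and 6.62% in green.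

What became of the activated part? The activated form splits three ways, to side product, to ring, and to open dimer at a rate that follows the substrate, which I took halfway between the charge and the survival. This selectivity, times the activated fraction, gave side product of 29.0% in grey, 42.7% in blue and 51.4% in green. So the survival stood above the side product in grey and below it in blue and green.

Could the open dimer, which counts double, pass the side product in the two warmer flasks? The side-product rate over twice the dimer rate was 1.55 in blue and 2.32 in green, so I committed to substrate in grey and side product in blue and green.

The forecast named substrate, side product and side product, at 33%, 38% and 48%, holding that the activated form “splits mainly to the side product”.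

The simulation gave substrate at 34.4% in grey, side product at 39.6% in blue and side product at 47.7% in green.

My survival in grey stood 7.3 percentage points above the substrate found, and that flask held 22.1% as open dimer. The neighbouring flask was grey run at 40 °C, with amounts and time held. Its survival came to 7.82%, against 41.7% in grey at its own temperature. That flask ended with 6.79% substrate, and the lead had passed from substrate to side product, at 47.0%.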